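Two numbers and a winner are wanted from you, and these are the flasks they concern.

| flask | substrate | reagent | free catalyst | remark | time |
|---|---|---|---|---|---|
| south-east | 0.40 M | 0.38 M | 2.3 mM | run made earlier |  |
| north-west | 0.40 M | 0.38 M | 14 mM | run made earlier |  |
| summer | 0.40 M | 0.380 M | 4.0 mM |  | 20 min |
| midnight | 0.40 M | 0.380 M | 16 mM |  | 5.0 min |

| run | time / min | product / % | substrate / % |
|---|---|---|---|
| south-east | 0.417 | 0.6 | 99.9 |
| south-east | 0.667 | 1.4 | 98.6 |
| south-east | 1.00 | 1.5 | 98.8 |
| south-east | 1.33 | 1.8 | 96.8 |
| south-east | 2.00 | 3.4 | 95.4 |
| south-east | 3.00 | 4.1 | 94.7 |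
| south-east | 5.00 | 8.1 | 91.9 |
| north-west | 0.417 | 3.8 | 94.8 |
| north-west | 0.667 | 7.2 | 91.2 |
| north-west | 1.00 | 9.5 | 88.0 |
| north-west | 1.33 | 13.0 | 85.3 |
| north-west | 2.00 | 18.5 | 78.6 |
| north-west | 3.00 | 24.9 | 72.3 |
| north-west | 5.00 | 36.7 | 61.7 |

(scatter of a reading: 0.5 percentage points)

- the winner by amount of product, in percent of the substrate charged; "neither" if no more than 2 percentage points parts them (summer / midnight / neither)
- how much product is there at the end, in percent of the substrate charged: summer
- how much product is there at the end, in percent of the substrate charged: midnight

- steps thought possible: reagent + catalyst intermediate A <-> catalyst intermediate B; catalyst intermediate A -> spent catalyst; substrate + free catalyst <-> catalyst intermediate A; catalyst intermediate B -> free catalyst + product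

The charges set no near stop: the reagent, here the limiting reagent, allows 95.0% of the substrate, so the matter is how fast that end is approached. Turn the question round and ask what would keep summer within 2 percentage points of midnight.

Take the rate to go with c(free catalyst) times c(substrate) times c(reagent). The last two are nearly equal, so the converted fraction x follows x = D/(D + H), where D, the dose, is c(free catalyst) charged times time. The last north-west reading gives 121 mM·min for H, the half-dose, the dose at which x reaches 0.5. The south-east run then comes out at 8.70%, and its last reading is 8.1%.

Both new flasks get 80.0 mM·min, which by my reckoning gives midnight 39.9%. Summer, though, receives just 20.0 mM·min of its nominal dose within the 5.00 min the runs cover. A tie asks 73.5 mM·min of it, so summer's later minutes must deliver 89.2% of their nominal share. Those minutes lie on average 10.0 min after the early ones, so the catalyst's working half-life must exceed 60.8 min. The north-west reading at 2.00 min gives H = 123 mM·min, too close to 121 mM·min to tell whether the half-life is that long. Since a step to spent catalyst is on the list, I lean to midnight, without firmness.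

The forecast says midnight, with 40% (38% to 43%) for midnight and 36% (30% to 41%) for summer: “Midnight is the likely winner, though not certain”.

The flask gives midnight, with 40.4% against 31.2% for summer.

    reagent + catalyst intermediate A ⇌ catalyst intermediate B (K = 1.97 M⁻¹, k = 2.07 M⁻¹ s⁻¹)
    catalyst intermediate A → spent catalyst (k = 0.00214 s⁻¹)
    substrate + free catalyst ⇌ catalyst intermediate A (K = 4.20 M⁻¹, k = 1.79 M⁻¹ s⁻¹)
    catalyst intermediate B → free catalyst + product (k = 0.197 s⁻¹)

At 20.0 min summer holds 65.2% of its catalyst charge as spent catalyst, while midnight at 5.00 min holds 22.9%. Read through the half-dose, summer's product is worth 54.7 mM·min, less than the 73.5 mM·min of a tie. In the neighbouring flask with 10.0 mM of free catalyst for 20 min, the dose is 200 mM·min, the half-dose gives 62.3%, and the flask holds 58.3%.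

The runs were computed for substances that don't exist; scatter was added.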